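**Retrosynthetic overview**
1. Target 17 ⇐ diether 16 by cleaving the two O-alkyl groups last (O-iPr on ring A, O-Me on ring B).
2. 16 ⇐ open-chain aryl enone ester 12: in one pot, chloride unmasks two phenols; one closes pyranone ring D (oxa-Michael), the other closes the seven-membered lactone-ether ring C (SNAr).
3. 12 ⇐ depside 9 + 3-methylbut-2-enoic acid 10 (Friedel–Crafts acylation at the only free position of ring B).
4. 9 ⇐ acid 6 + phenol 7 (ester); 6 ⇐ aldehyde 1 by SNAr with isopropoxide, then lithiation/carboxylation.
5. Ring order: benzene rings A and B are bought; rings D and C are formed together in step 5.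

Assumption: the target SMILES has no stereocentre, so the compound is achiral and no asymmetric step is needed (ring A = formyl-bearing benzene, B = central benzene, C = dioxepinone, D = dihydropyranone).

**Step 1**
Reactants: 1 2,6-difluoro-4-methylbenzaldehyde
Product: 2 2-fluoro-4-methyl-6-(propan-2-yloxy)benzaldehyde
Conditions: i-PrOH (1.05 equiv), NaH (1.05 equiv), THF, 0 °C → rt
Reagents that add atoms: propan-2-ol, CC(C)O
Why: Nucleophilic aromatic substitution (SNAr) of a fluoride ortho to the formyl group by isopropoxide; 1 is symmetric so only one mono-ether exists, and the new alkoxy group deactivates the ring against a second substitution.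

**Step 2**
Reactants: 2 2-fluoro-4-methyl-6-(propan-2-yloxy)benzaldehyde
Product: 6 2-fluoro-3-formyl-6-methyl-4-(propan-2-yloxy)benzoic acid, via lithium amino alkoxide 3 (not isolated), via aryllithium 4 (not isolated), via lithium carboxylate 5 (not isolated)
Conditions: 1-methylpiperazine + n-BuLi (gives lithium 4-methylpiperazin-1-ide), THF, −20 °C; s-BuLi, −78 °C; CO2, −78 °C → rt; aq. HCl
Reagents that add atoms: carbon dioxide, O=C=O
Why: In situ protection of the aldehyde as a lithium α-amino alkoxide followed by fluorine-directed ortho-lithiation and carboxylation; the only ring C–H acidified by an ortho fluorine is the one between F and CH3 (the other lies beside the bulky, poorly coordinating O-iPr group), CO2 traps the aryllithium below the temperature of LiF loss, and acid work-up releases the aldehyde.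

**Step 3**
Reactants: 6 2-fluoro-3-formyl-6-methyl-4-(propan-2-yloxy)benzoic acid; 7 2,3,4-trimethoxy-6-methylphenol
Product: 9 2,3,4-trimethoxy-6-methylphenyl 2-fluoro-3-formyl-6-methyl-4-(propan-2-yloxy)benzoate, via acid chloride 8 (not isolated)
Conditions: (COCl)2, DMF (cat.), CH2Cl2, 0 °C → rt, evaporate; then 7, Et3N, DMAP (cat.), CH2Cl2, 0 °C → rt
Reagents that add atoms: none
Why: Acyl chloride formation and DMAP-catalysed esterification of the only hydroxyl of 7; the aldehyde is meta to the carboxyl so no cyclic pseudo-chloride forms, and acylation is far faster than SNAr at the C–F bond.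

**Step 4**
Reactants: 9 2,3,4-trimethoxy-6-methylphenyl 2-fluoro-3-formyl-6-methyl-4-(propan-2-yloxy)benzoate; 10 3-methylbut-2-enoic acid
Product: 12 2,3,4-trimethoxy-6-methyl-5-(3-methylbut-2-enoyl)phenyl 2-fluoro-3-formyl-6-methyl-4-(propan-2-yloxy)benzoate, via mixed anhydride 11 (not isolated)
Conditions: TFAA (3 equiv), TfOH (0.2 equiv), CH2Cl2, 0 °C → rt
Reagents that add atoms: none
Why: Friedel–Crafts acylation by the acylium ion from mixed anhydride 11 at the single free position of ring B, which is ortho and para to two methoxy groups (the position acylated in related tetra-oxygenated toluenes), while electron-poor ring A is inert and the non-chelating Brønsted-acid conditions leave the O-iPr group, the ortho methoxy group and the aldehyde intact.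

**Step 5**
Reactants: 12 2,3,4-trimethoxy-6-methyl-5-(3-methylbut-2-enoyl)phenyl 2-fluoro-3-formyl-6-methyl-4-(propan-2-yloxy)benzoate
Product: 16 3-O-isopropyl-6-O-methyl diether of depsidone 17 (rings C and D closed), via hydroxy enone 13 (not isolated), via chromanone ester 14 (not isolated), via chromanone phenol 15 (not isolated)
Conditions: LiCl (8 equiv), AcOH (1.1 equiv), NMP (0.02 M), 140 °C
Reagents that add atoms: none
Why: Proposed new method: chloride removes by SN2 the methyl groups of the two methoxy groups whose phenoxides are stabilised by the aryl ketone (the ortho one helped by Li chelation to the carbonyl, the para one once the ketone is held coplanar in the chromanone), the closest known reaction being LiCl dealkylation of acyl-activated anisoles in hot amide solvents; the ortho phenol, protonated by AcOH with LiOAc as base, adds to the enone (6-endo oxa-Michael, as in base-catalysed closure of ortho-hydroxyaryl enones to chroman-4-ones) to give ring D, and the para phenoxide displaces the fluoride flanked by CHO and ester carbonyl (intramolecular SNAr, as in depsidone syntheses from 2-halobenzoates) to give ring C, while the unactivated middle OMe and the secondary O-iPr resist chloride and the hindered 2,6-disubstituted benzoate resists acyl migration; no stereocentre is formed.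

**Step 6**
Reactants: 16 3-O-isopropyl-6-O-methyl diether of depsidone 17
Product: 17 CNP0271978.0 (4-formyl-3,6-dihydroxy-1,9-dimethyl depsidone fused at C7-O/C8 to a 2,2-dimethyl-2,3-dihydropyran-4-one)
Conditions: BBr3 (6 equiv), CH2Cl2, −78 → 0 °C; then H2O
Reagents that add atoms: none
Why: Lewis-acid cleavage of aryl alkyl ethers by BBr3, which removes the isopropyl ether ortho to the aldehyde and the hindered out-of-plane methyl ether of ring B at or below 0 °C, conditions under which the diaryl ether, the aryl lactone, the aldehyde (held as a boron chelate) and the 2,2-dimethylchromanone survive; no stereocentre is present.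

**Compound list**
1 | 2,6-difluoro-4-methylbenzaldehyde | Cc1cc(F)c(C=O)c(F)c1 | starting material
2 | 2-fluoro-4-methyl-6-(propan-2-yloxy)benzaldehyde | Cc1cc(F)c(C=O)c(OC(C)C)c1 | intermediate
3 | lithium α-amino alkoxide of 2 with 1-methylpiperazine (racemic, not isolated) | Cc1cc(F)c(C(O[Li])N2CCN(C)CC2)c(OC(C)C)c1 | intermediate
4 | 3-lithio derivative of 3, lithium between F and CH3 (racemic, not isolated) | Cc1cc(OC(C)C)c(C(O[Li])N2CCN(C)CC2)c(F)c1[Li] | intermediate
5 | lithium carboxylate of the protected acid (racemic, not isolated) | Cc1cc(OC(C)C)c(C(O[Li])N2CCN(C)CC2)c(F)c1C(=O)O[Li] | intermediate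
6 | 2-fluoro-3-formyl-6-methyl-4-(propan-2-yloxy)benzoic acid | Cc1cc(OC(C)C)c(C=O)c(F)c1C(=O)O | intermediate
7 | 2,3,4-trimethoxy-6-methylphenol | Cc1cc(OC)c(OC)c(OC)c1O | starting material
8 | 2-fluoro-3-formyl-6-methyl-4-(propan-2-yloxy)benzoyl chloride (not isolated) | Cc1cc(OC(C)C)c(C=O)c(F)c1C(=O)Cl | intermediate
9 | 2,3,4-trimethoxy-6-methylphenyl 2-fluoro-3-formyl-6-methyl-4-(propan-2-yloxy)benzoate | Cc1cc(OC(C)C)c(C=O)c(F)c1C(=O)Oc1c(C)cc(OC)c(OC)c1OC | intermediate
10 | 3-methylbut-2-enoic acid | CC(C)=CC(=O)O | starting material
11 | 3-methylbut-2-enoic trifluoroacetic anhydride (not isolated) | CC(C)=CC(=O)OC(=O)C(F)(F)F | intermediate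
12 | 2,3,4-trimethoxy-6-methyl-5-(3-methylbut-2-enoyl)phenyl 2-fluoro-3-formyl-6-methyl-4-(propan-2-yloxy)benzoate | Cc1cc(OC(C)C)c(C=O)c(F)c1C(=O)Oc1c(C)c(C(=O)C=C(C)C)c(OC)c(OC)c1OC | intermediate
13 | 4-hydroxy-2,3-dimethoxy-6-methyl-5-(3-methylbut-2-enoyl)phenyl 2-fluoro-3-formyl-6-methyl-4-(propan-2-yloxy)benzoate (not isolated) | Cc1cc(OC(C)C)c(C=O)c(F)c1C(=O)Oc1c(C)c(C(=O)C=C(C)C)c(O)c(OC)c1OC | intermediate
14 | 7,8-dimethoxy-2,2,5-trimethyl-4-oxo-3,4-dihydro-2H-chromen-6-yl 2-fluoro-3-formyl-6-methyl-4-(propan-2-yloxy)benzoate (not isolated) | Cc1cc(OC(C)C)c(C=O)c(F)c1C(=O)Oc1c(C)c2c(c(OC)c1OC)OC(C)(C)CC2=O | intermediate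
15 | 7-hydroxy-8-methoxy-2,2,5-trimethyl-4-oxo-3,4-dihydro-2H-chromen-6-yl 2-fluoro-3-formyl-6-methyl-4-(propan-2-yloxy)benzoate (present as lithium phenoxide, not isolated) | Cc1cc(OC(C)C)c(C=O)c(F)c1C(=O)Oc1c(C)c2c(c(OC)c1O)OC(C)(C)CC2=O | intermediate
16 | target skeleton with O-isopropyl at C3 of ring A and O-methyl at C6 of ring B (depsidone numbering) | Cc1cc(OC(C)C)c(C=O)c2c1C(=O)Oc1c(C)c3c(c(OC)c1O2)OC(C)(C)CC3=O | intermediate
17 | CNP0271978.0: 4-formyl-3,6-dihydroxy-1,9-dimethyl-11-oxo-dibenzo[b,e][1,4]dioxepine (depsidone) with a 2,2-dimethyl-2,3-dihydropyran-4-one fused through O at C7 and C=O at C8; achiral | Cc1cc(O)c(C=O)c2c1C(=O)Oc1c(C)c3c(c(O)c1O2)OC(C)(C)CC3=O | target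

**Step count and risks**
Total steps: 6. Longest linear sequence: 6 (1 → 2 → 6 → 9 → 12 → 16 → 17); 7 and 10 enter convergently.

Steps most likely to fail:

Step 5 (double ring closure). The ortho methoxy group sits on a ketone that is twisted out of the ring plane before cyclisation, so its cleavage by chloride may be slow. Fluoride/chloride exchange at the activated C–F bond and acyl migration to the freed phenoxide could also intervene. The fallback closes the rings one after the other and sets out from phenol 7. Heating 7 with acid 10 in P2O5/MeSO3H at 70 °C acylates C5, after which the neighbouring methoxy oxygen attacks the protonated enone and loses its methyl group. This gives 6-hydroxy-7,8-dimethoxy-2,2,5-trimethylchroman-4-one F1 with ring D already closed. Esterification of F1 with acid chloride 8 (Et3N, DMAP, CH2Cl2) brings the material back to the route at 14. From 14, LiCl in NMP only has to do the para-selective 7-O-demethylation and the SNAr closure to 16 (no AcOH needed).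

Step 2 (site of lithiation). Deprotonation next to the O-iPr group instead of next to fluorine would give the wrong acid. The fallback reverses the order of the two operations and sets out from aldehyde 1. The same amino alkoxide protection, s-BuLi and CO2 sequence on symmetric 1 can give only one product, 2,4-difluoro-3-formyl-6-methylbenzoic acid F2. SNAr on the carboxylate of F2 with KOi-Pr in i-PrOH at 40–60 °C then takes the 4-fluorine, because the 2-fluorine is flanked on both sides and shielded by the neighbouring carboxylate. This gives 6, where the fallback rejoins the route.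

Step 4 (acylation of the depside). The reacting position is flanked by CH3 and OCH3, and the acid could activate the aldehyde of ring A toward hydroxyalkylation of ring B. The fallback acylates ring B before ring A is attached and sets out from phenol 7. Treating 7 with acid 10 and excess TFAA/TfOH masks the phenol in situ and gives 2,3,4-trimethoxy-6-methyl-5-(3-methylbut-2-enoyl)phenyl trifluoroacetate F3. Methanolysis (NaHCO3, MeOH, rt) frees 1-(3-hydroxy-4,5,6-trimethoxy-2-methylphenyl)-3-methylbut-2-en-1-one F4. Esterification of F4 with acid chloride 8 (Et3N, DMAP, CH2Cl2) brings the material back to the route at 12.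

**Further compounds**
F1 | step 5 | 6-hydroxy-7,8-dimethoxy-2,2,5-trimethylchroman-4-one | Cc1c(O)c(OC)c(OC)c2OC(C)(C)CC(=O)c12
F2 | step 2 | 2,4-difluoro-3-formyl-6-methylbenzoic acid | Cc1cc(F)c(C=O)c(F)c1C(=O)O
F3 | step 4 | 2,3,4-trimethoxy-6-methyl-5-(3-methylbut-2-enoyl)phenyl trifluoroacetate | Cc1c(OC(=O)C(F)(F)F)c(OC)c(OC)c(OC)c1C(=O)C=C(C)C
F4 | step 4 | 1-(3-hydroxy-4,5,6-trimethoxy-2-methylphenyl)-3-methylbut-2-en-1-one | Cc1c(O)c(OC)c(OC)c(OC)c1C(=O)C=C(C)C
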